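## Structural features

The target is a diaryl ether made of two benzene rings only. Ring A is a 3-hydroxy-5-sulfooxyphenyl group and ring B a 2,6-dihydroxy-4-sulfooxyphenyl group, joined through the oxygen on C1 of ring A and C1' of ring B. There is no stereocentre, so no stereocentres stand next to each other and nothing needs three-dimensional control. Ring A carries oxygen on C1, C3 and C5, and the three oxygens all differ: aryl ether, free hydroxyl, sulfate monoester. Ring B carries oxygen on C1', C2', C4' and C6'; the ether oxygen lies between two hydroxyls, so the aryl–oxygen bond on that side is flanked on both ortho positions. The fragile groups are the two aryl hydrogen sulfates (lost under acid, heat or strong nucleophiles, best carried as salts) and the electron-rich polyphenol rings, which oxidise easily and can undergo C-sulfonation. The real difficulty is sorting five phenolic oxygens into three classes (two sulfated, three free, one in the ether) and making the hindered ether link. The key step uses the 1,3,5-oxygen array of ring A: the C3 oxygen comes from a ketene carbonyl, the C5 oxygen from an ynol ether, and the C1 oxygen is already bonded to ring B, so ring A is born with its oxygens told apart.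

## Logic of the disconnections

28 back to 26. The three benzylic C–O bonds are cut (on the C3, C2' and C6' oxygens) and the sulfate protons are exchanged for sodium. Hydrogenolysis is one of the few deprotections that aryl sulfates tolerate, and one kind of protecting group then covers all three phenols that stay free. The forward step needs a catalyst free of pyridine and sulfates kept as salts, with acid applied only at the very end and cold.

26 back to 25. The two aryl O–S bonds are cut. The sulfates are the most fragile groups, so they go on late and onto the only two free phenols. This leaves 25 as a neutral compound that can be chromatographed. The forward step must sulfate on oxygen rather than on the electron-rich carbons of ring A, and must go to completion at both sites.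

25 back to 24, and 24 back to 22 and 23. Two O–Si bonds are cut, then one benzylic C–O bond. The ring construction delivers the C3 oxygen free and the C5 oxygen silylated; because the silyl ethers of both rings fall together, the silylated oxygens become the sulfate sites and the free phenol must first be benzylated. Both sulfate positions are then unveiled in one operation. The alkylation must not move silyl groups, and the fluoride step must not oxidise the liberated ring B phenol.

22 back to 9 and 17. The C3–C4 and C5–C6 bonds of ring A are cut. Ring A falls into a four-carbon and a two-carbon unit, and the hindered aryl–oxygen bond becomes a vinylic C–O bond on a four-membered enone. Tracing the atoms through the cascade shows that the oxygen of 17 ends meta to both other oxygens, so the structures of 9, 17 and 22 are consistent as drawn. The forward step demands thermal opening of a vinylogous-ester cyclobutenone, correct regiochemistry in the ketene–alkyne union, capture of the ketene by 17 rather than by the product phenol, and thermal survival of 17.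

9 back to 5 and 7 (through 8), and 7 back to 6. The vinylic C3–O bond is cut. Addition–elimination at an sp2 carbon of a small flat ring is little affected by the two ortho substituents of 5. A direct exchange of 5 onto 6 would run uphill, because aryloxide is a better leaving group than ethoxide; the four-carbon unit is therefore activated as 8, whose chloride leaves irreversibly. The forward step needs 8 to be made and used cold, with no excess chlorinating agent left to acylate 5.

5 back to 3 and 4, 3 back to 2, 2 back to 1. The O–Si bond on the unhindered oxygen is cut, then the C–O bond at the carbon para to the hydroxyl of 1 (through the quinone). Selective benzylation of the two outer hydroxyls of a 1,2,3-triol is not dependable; in 1 the two benzyl groups are already in place and the fourth oxygen enters at the single para position. The two hydroxyls of 3 then differ sharply in steric access. The forward steps need para-selective oxidation and clean mono-silylation.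

17 back to 15, 15 back to 13, 13 back to 10 and 4. The second π bond of the alkyne is cut (as H and Br), then the C–Br bond, then the O–Si bond together with the ring bonds of 10. The parent siloxyacetylene is not assumed to be purchasable; the classical vinyl ether to bromovinyl ether to alkynyl ether sequence reaches it from bulk chemicals. The forward steps need low temperature and a cis arrangement of oxygen and bromine in 15, so that H and Br are anti for elimination.

## Other disconnections considered

Alternative 1: The cut removes the C5–O and C4'–O bonds, leaving the tris-silyl diaryl ether A1 with hydrogen at both positions. Forward, an iridium catalyst from [Ir(OMe)(cod)]2 and 4,4'-di-tert-butyl-2,2'-bipyridine with bis(pinacolato)diboron would borylate the only two C–H bonds that have no ortho neighbour, giving bis(boronate) A2. KHSO5 in the same flask would then turn both C–B bonds into hydroxyls, giving diol A3.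
- In favour: the two oxygens that will carry the sulfates appear free while the other three stay silylated, so sulfation and fluoride deprotection finish the synthesis without hydrogenolysis. Sterically governed borylation followed by oxidation is well-established chemistry.
- Against: A1 still requires the hindered diaryl ether bond to be made by copper coupling of a 2,6-dioxygenated phenol. Site selectivity rests on sterics alone in two very electron-rich, slowly borylating rings. KHSO5 could over-oxidise the new para-aryloxyphenol of ring B or loosen silyl ethers.
- Comparison: on step count this alternative is the better plan (about half the operations), and on precedent for its key step it is also the better. On the final deprotection the two are equal. The chosen plan is stronger only in that it avoids the hindered aryl–oxygen coupling altogether and fixes the oxygen pattern by the origin of the atoms and not by relative rates.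

Alternative 2: The cut removes the C2'–C3' and C6'–C5' bonds of ring B. Forward, the ring A phenol A4 would be alkylated to the aryloxymalonate A5, and sodium benzyloxide (NaOCH2Ph) in hot toluene would condense A5 with the enol ether diester A6 in two Claisen acylations to give the fully substituted ring B in A7.
- In favour: the ether bond is made by a simple SN2 reaction, ring B arrives with all four oxygens, and the all-benzyl ester and alkoxide set avoids ester scrambling.
- Against: the methine of A5 is acidic, and its enolate makes both ester carbonyls poor electrophiles. A6 must react twice as a carbon nucleophile, and retro-Claisen cleavage competes. Hot alkoxide endangers the aryl silyl ether. A7 carries two ester groups that must be removed by hydrogenolysis and double decarboxylation. Its oxygen pattern (C4' benzylated, C2' and C6' free) is the reverse of what is needed, so C2' and C6' must be capped before the benzyl groups come off. A4 itself needs a statistical desymmetrisation of phloroglucinol.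
- Comparison: the two plans are equal in avoiding a hindered aryl–oxygen coupling. On mechanism the chosen plan has fewer competing acid–base traps, and on step economy it is shorter after the key step.

Alternative 3: The cut removes the C1'–C2' bond of ring B. Forward, the linear keto enol-ether ester A8 would be treated with LiN(SiMe3)2 or NaH in tetrahydrofuran; the carbon bearing the aryloxy group attacks the ester in an intramolecular Claisen reaction and the ring aromatises to resorcinol A9.
- In favour: the ring closure is six-membered, regiospecific and driven by aromatisation, in the manner of polyketide folding. The ether bond again comes from an SN2 reaction on an α-halo ketone, and no ester groups remain to be removed.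
- Against: A8 takes several steps and must have the ketone and the ester-bearing CH2 cis on the enol ether. The most acidic site of A8 is the methylene next to the ester, not the aryloxy-bearing carbon, so the productive enolate forms only by equilibration. A9 again has C2' and C6' free and C4' benzylated, so a capping step precedes debenzylation. A4 is needed here too.
- Comparison: on precedent for the ring-forming event this alternative is the equal of the chosen plan or better. On differentiation of the oxygens and on total step count the chosen plan is somewhat ahead, because its key product needs only one protection before the sulfate sites are unveiled.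

Key step: step 9

Remark: the target is drawn as the free bis(hydrogen sulfate); the sulfates are carried as the disodium salt and the acid is released only in the last operation on a cold acidic resin, because aryl hydrogen sulfates hydrolyse under their own acidity when warmed.
Remark: compounds 1, 4, 6, 10 and 23 are taken as catalogue chemicals.

## Steps

Step 1
Reactants: 1 3,5-bis(benzyloxy)phenol
Product: 2 2,6-bis(benzyloxy)-1,4-benzoquinone
Conditions: (KSO3)2NO (2.5 equiv), aq KH2PO4, acetone–H2O, 0 °C → rt
Reagents that add atoms: potassium nitrosodisulfonate, [K+].[K+].[O]N(S(=O)(=O)[O-])S(=O)(=O)[O-]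
Why: Teuber oxidation: the phenoxyl radical of 1 is trapped at its only para carbon by a second nitrosodisulfonate radical, and loss of imidodisulfonate gives the para-quinone. Both benzyloxy groups activate that carbon, and attack at an ortho carbon would lead to the less stable ortho-quinone.

Step 2
Reactants: 2 2,6-bis(benzyloxy)-1,4-benzoquinone
Product: 3 2,6-bis(benzyloxy)benzene-1,4-diol
Conditions: Na2S2O4, EtOAc–H2O, rt, under argon
Reagents that add atoms: none
Why: Dithionite reduction of a quinone to its hydroquinone; benzyl ethers are inert to it. The air-sensitive diol is kept under argon and silylated promptly.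

Step 3
Reactants: 3 2,6-bis(benzyloxy)benzene-1,4-diol; 4 chlorotriisopropylsilane
Product: 5 2,6-bis(benzyloxy)-4-(triisopropylsilyloxy)phenol
Conditions: i-Pr3SiCl (1.05 equiv), imidazole, DMF, 0 °C
Reagents that add atoms: chlorotriisopropylsilane (compound 4), CC(C)[Si](Cl)(C(C)C)C(C)C
Why: Silylation with a bulky silyl chloride and imidazole is governed by sterics: the 1-hydroxyl sits between two benzyloxy groups, while the 4-hydroxyl has two ortho hydrogens and should react alone.

Step 4
Reactants: 6 3-ethoxycyclobut-2-en-1-one
Product: 7 cyclobutane-1,3-dione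
Conditions: 1 M HCl (aq), rt
Reagents that add atoms: water, O
Why: Acid hydrolysis of a vinylogous ester (enol ether hydrolysis) to the 1,3-dione, a strongly acidic enol that is used soon after isolation.

Step 5
Reactants: 7 cyclobutane-1,3-dione; 5 2,6-bis(benzyloxy)-4-(triisopropylsilyloxy)phenol
Product: 9 3-[2,6-bis(benzyloxy)-4-(triisopropylsilyloxy)phenoxy]cyclobut-2-en-1-one, via 3-chlorocyclobut-2-en-1-one 8 (not isolated)
Conditions: 7 (1.3 equiv), (COCl)2 (1.25 equiv), DMF (cat.), CH2Cl2, 0 °C; then Et3N, 5 (1.0 equiv), 0 °C → rt
Reagents that add atoms: none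
Why: Oxalyl chloride with DMF catalysis converts the enolised dione into its vinylogous acid chloride, and the phenoxide of 5 then substitutes at C3 by addition–elimination. Chloride is a far better leaving group than the aryloxide, so the substitution is irreversible, unlike an exchange on the ethyl enol ether 6.

Step 6
Reactants: 10 tetrahydrofuran; 4 chlorotriisopropylsilane
Product: 13 triisopropyl(vinyloxy)silane, via 2-lithiotetrahydrofuran 11 (not isolated), via lithium ethenolate 12 (not isolated)
Conditions: n-BuLi, THF, rt, 16 h; then i-Pr3SiCl, DMPU, 0 °C → rt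
Reagents that add atoms: chlorotriisopropylsilane (compound 4), CC(C)[Si](Cl)(C(C)C)C(C)C
Why: α-Lithiation of tetrahydrofuran and cycloreversion of 11 release ethene and the acetaldehyde enolate 12, which the hindered silyl chloride traps on oxygen (enolate O-silylation).

Step 7
Reactants: 13 triisopropyl(vinyloxy)silane
Product: 15 (Z)-(2-bromoethenyloxy)triisopropylsilane, via (1,2-dibromoethoxy)triisopropylsilane 14 (not isolated)
Conditions: Br2, CH2Cl2, −78 °C; then Et3N, −78 °C → rt
Reagents that add atoms: bromine, BrBr
Why: Bromine addition to the enol ether followed by amine-induced loss of HBr from the α-bromo ether (bromination–dehydrobromination), the sequence used for 2-bromovinyl alkyl and trimethylsilyl ethers. The cis isomer is expected to predominate.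

Step 8
Reactants: 15 (Z)-(2-bromoethenyloxy)triisopropylsilane
Product: 17 (triisopropylsilyloxy)acetylene, via lithium (triisopropylsilyloxy)acetylide 16 (not isolated)
Conditions: LiN(i-Pr)2 (2.2 equiv), THF, −78 °C; then aq NH4Cl, −78 → 0 °C
Reagents that add atoms: none
Why: Anti E2 dehydrobromination of the cis-bromovinyl ether gives the ynol ether, which the second equivalent of amide deprotonates to 16; any trans isomer can reach 16 by α-lithiation and 1,2-shift. The linear C≡C–O unit keeps silicon out of reach of the carbanion, so no silyl shift is expected before the cold quench.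

Step 9
Reactants: 9 3-[2,6-bis(benzyloxy)-4-(triisopropylsilyloxy)phenoxy]cyclobut-2-en-1-one; 17 (triisopropylsilyloxy)acetylene
Product: 22 3-[2,6-bis(benzyloxy)-4-(triisopropylsilyloxy)phenoxy]-5-(triisopropylsilyloxy)phenol, via vinylketene 18 (not isolated), via vinylcyclobutenone 19 (not isolated), via dienylketene 20 (not isolated), via cyclohexadienone 21 (not isolated)
Conditions: 17 (2.5 equiv), toluene, 80 → 110 °C, slow addition of 9, under argon
Reagents that add atoms: none
Why: Proposed new method: the thermal cyclobutenone–ynol ether benzannulation (Danheiser benzannulation) is established for alkyl- and aryl-substituted cyclobutenones with siloxyalkynes, and its extension to a 3-aryloxy (vinylogous ester) cyclobutenone is reasoned from the 3-siloxy-4-vinylcyclobutenone that every such annulation passes through, which also bears oxygen on C3 and opens readily. Conrotatory four-electron opening of 9 should give vinylketene 18, whose electrophilic ketene carbon is attacked by the unsubstituted, nucleophilic carbon of 17, so the [2+2] cycloaddition forms C3–C4 and C5–C6 and gives 19. A second four-electron opening of 19 gives dienylketene 20 reversibly, so the isomer with ketene and vinyl groups cis on the central double bond is drained off. Ring A closes by a thermal disrotatory six-electron electrocyclisation of 20 to 21, which tautomerises to phenol 22. No stereocentre is formed. The step needs regioselectivity in the ketene–alkyne union, which the polarisation of the ynol ether supplies (a direct [4+2] union would give the same constitution, since both flanking ring carbons carry hydrogen), and capture of 18 by the alkyne rather than by the product phenol, which excess 17 and slow addition of 9 should secure. The medium is neutral and aprotic, so the vinylogous aryl ester, the silyl ethers and the benzyl ethers should survive.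

Step 10
Reactants: 22 3-[2,6-bis(benzyloxy)-4-(triisopropylsilyloxy)phenoxy]-5-(triisopropylsilyloxy)phenol; 23 benzyl bromide
Product: 24 {3-(benzyloxy)-5-[2,6-bis(benzyloxy)-4-(triisopropylsilyloxy)phenoxy]phenoxy}triisopropylsilane
Conditions: BnBr, K2CO3, acetone, 50 °C
Reagents that add atoms: benzyl bromide (compound 23), BrCc1ccccc1
Why: Williamson ether synthesis (SN2) on the only free phenol; carbonate in acetone is mild enough to leave the hindered aryl silyl ethers in place.

Step 11
Reactants: 24 {3-(benzyloxy)-5-[2,6-bis(benzyloxy)-4-(triisopropylsilyloxy)phenoxy]phenoxy}triisopropylsilane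
Product: 25 3-(benzyloxy)-5-[2,6-bis(benzyloxy)-4-hydroxyphenoxy]phenol
Conditions: Bu4NF (2.4 equiv), AcOH (2.4 equiv), THF, 0 °C, degassed
Reagents that add atoms: none
Why: Fluoride cleavage of both aryl silyl ethers, driven by Si–F bond formation. Acetic acid keeps the liberated phenols protonated, which limits air oxidation of the electron-rich ring B phenol.

Step 12
Reactants: 25 3-(benzyloxy)-5-[2,6-bis(benzyloxy)-4-hydroxyphenoxy]phenol
Product: 26 disodium 3-(benzyloxy)-5-[2,6-bis(benzyloxy)-4-(sulfonatooxy)phenoxy]phenyl sulfate
Conditions: SO3·pyridine (6 equiv), pyridine, rt; then aq NaHCO3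
Reagents that add atoms: sulfur trioxide–pyridine complex, [O-]S(=O)(=O)[n+]1ccccc1; sodium hydrogencarbonate, [Na+].OC([O-])=O
Why: O-Sulfation of phenols with the SO3·pyridine complex; room temperature should keep the electron-rich ring A from C-sulfonation. Exchange to the sodium salt removes pyridine, which would inhibit the hydrogenolysis that follows.

Step 13
Reactants: 26 disodium 3-(benzyloxy)-5-[2,6-bis(benzyloxy)-4-(sulfonatooxy)phenoxy]phenyl sulfate
Product: 28 3-[2,6-dihydroxy-4-(sulfooxy)phenoxy]-5-hydroxyphenyl hydrogen sulfate (target), via disodium salt 27 (not isolated)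
Conditions: H2 (1 atm), Pd/C, MeOH–H2O, rt; filter; Dowex 50W (H+ form), H2O, 0 °C; freeze-dry
Reagents that add atoms: none
Why: Hydrogenolysis of the three benzyl ethers over Pd/C, which aryl sulfate salts tolerate, followed by cation exchange on a sulfonic acid resin in the cold to release the bis(hydrogen sulfate).

## Compound list

1 | 3,5-bis(benzyloxy)phenol | Oc1cc(OCc2ccccc2)cc(OCc2ccccc2)c1 | starting material
2 | 2,6-bis(benzyloxy)-1,4-benzoquinone | O=C1C=C(OCc2ccccc2)C(=O)C(OCc2ccccc2)=C1 | intermediate
3 | 2,6-bis(benzyloxy)benzene-1,4-diol | Oc1cc(OCc2ccccc2)c(O)c(OCc2ccccc2)c1 | intermediate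
4 | chlorotriisopropylsilane | CC(C)[Si](Cl)(C(C)C)C(C)C | starting material
5 | 2,6-bis(benzyloxy)-4-(triisopropylsilyloxy)phenol | Oc1c(OCc2ccccc2)cc(O[Si](C(C)C)(C(C)C)C(C)C)cc1OCc1ccccc1 | intermediate
6 | 3-ethoxycyclobut-2-en-1-one | CCOC1=CC(=O)C1 | starting material
7 | cyclobutane-1,3-dione | O=C1CC(=O)C1 | intermediate
8 | 3-chlorocyclobut-2-en-1-one | O=C1C=C(Cl)C1 | intermediate
9 | 3-[2,6-bis(benzyloxy)-4-(triisopropylsilyloxy)phenoxy]cyclobut-2-en-1-one | O=C1C=C(Oc2c(OCc3ccccc3)cc(O[Si](C(C)C)(C(C)C)C(C)C)cc2OCc2ccccc2)C1 | intermediate
10 | tetrahydrofuran | C1CCOC1 | starting material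
11 | 2-lithiotetrahydrofuran | [Li]C1CCCO1 | intermediate
12 | lithium ethenolate | [Li]OC=C | intermediate
13 | triisopropyl(vinyloxy)silane | C=CO[Si](C(C)C)(C(C)C)C(C)C | intermediate
14 | (1,2-dibromoethoxy)triisopropylsilane (racemic) | BrCC(Br)O[Si](C(C)C)(C(C)C)C(C)C | intermediate
15 | (Z)-(2-bromoethenyloxy)triisopropylsilane | Br/C=C\O[Si](C(C)C)(C(C)C)C(C)C | intermediate
16 | lithium (triisopropylsilyloxy)acetylide | [Li]C#CO[Si](C(C)C)(C(C)C)C(C)C | intermediate
17 | (triisopropylsilyloxy)acetylene | C#CO[Si](C(C)C)(C(C)C)C(C)C | intermediate
18 | 3-[2,6-bis(benzyloxy)-4-(triisopropylsilyloxy)phenoxy]buta-1,3-dien-1-one (vinylketene) | C=C(C=C=O)Oc1c(OCc2ccccc2)cc(O[Si](C(C)C)(C(C)C)C(C)C)cc1OCc1ccccc1 | intermediate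
19 | 4-{1-[2,6-bis(benzyloxy)-4-(triisopropylsilyloxy)phenoxy]ethenyl}-3-(triisopropylsilyloxy)cyclobut-2-en-1-one (racemic) | C=C(Oc1c(OCc2ccccc2)cc(O[Si](C(C)C)(C(C)C)C(C)C)cc1OCc1ccccc1)C1C(=O)C=C1O[Si](C(C)C)(C(C)C)C(C)C | intermediate
20 | (3E)-5-[2,6-bis(benzyloxy)-4-(triisopropylsilyloxy)phenoxy]-3-(triisopropylsilyloxy)hexa-1,3,5-trien-1-one (ketene and vinyl groups cis) | O=C=C/C(O[Si](C(C)C)(C(C)C)C(C)C)=C\C(=C)Oc1c(OCc2ccccc2)cc(O[Si](C(C)C)(C(C)C)C(C)C)cc1OCc1ccccc1 | intermediate
21 | 5-[2,6-bis(benzyloxy)-4-(triisopropylsilyloxy)phenoxy]-3-(triisopropylsilyloxy)cyclohexa-2,4-dien-1-one | O=C1CC(Oc2c(OCc3ccccc3)cc(O[Si](C(C)C)(C(C)C)C(C)C)cc2OCc2ccccc2)=CC(O[Si](C(C)C)(C(C)C)C(C)C)=C1 | intermediate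
22 | 3-[2,6-bis(benzyloxy)-4-(triisopropylsilyloxy)phenoxy]-5-(triisopropylsilyloxy)phenol | Oc1cc(O[Si](C(C)C)(C(C)C)C(C)C)cc(Oc2c(OCc3ccccc3)cc(O[Si](C(C)C)(C(C)C)C(C)C)cc2OCc2ccccc2)c1 | intermediate
23 | benzyl bromide | BrCc1ccccc1 | starting material
24 | {3-(benzyloxy)-5-[2,6-bis(benzyloxy)-4-(triisopropylsilyloxy)phenoxy]phenoxy}triisopropylsilane | CC(C)[Si](Oc1cc(OCc2ccccc2)cc(Oc2c(OCc3ccccc3)cc(O[Si](C(C)C)(C(C)C)C(C)C)cc2OCc2ccccc2)c1)(C(C)C)C(C)C | intermediate
25 | 3-(benzyloxy)-5-[2,6-bis(benzyloxy)-4-hydroxyphenoxy]phenol | Oc1cc(OCc2ccccc2)cc(Oc2c(OCc3ccccc3)cc(O)cc2OCc2ccccc2)c1 | intermediate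
26 | disodium 3-(benzyloxy)-5-[2,6-bis(benzyloxy)-4-(sulfonatooxy)phenoxy]phenyl sulfate | [Na+].[Na+].[O-]S(=O)(=O)Oc1cc(OCc2ccccc2)cc(Oc2c(OCc3ccccc3)cc(OS(=O)(=O)[O-])cc2OCc2ccccc2)c1 | intermediate
27 | disodium 3-[2,6-dihydroxy-4-(sulfonatooxy)phenoxy]-5-hydroxyphenyl sulfate | [Na+].[Na+].[O-]S(=O)(=O)Oc1cc(O)cc(Oc2c(O)cc(OS(=O)(=O)[O-])cc2O)c1 | intermediate
28 | 3-[2,6-dihydroxy-4-(sulfooxy)phenoxy]-5-hydroxyphenyl hydrogen sulfate | O=S(=O)(O)Oc1cc(O)cc(Oc2c(O)cc(OS(=O)(=O)O)cc2O)c1 | target

## Step count and risks

Total steps: 13. Longest linear sequence: 9 steps (1, 2, 3, 5, 9, 10, 11, 12, 13, from compound 1). The branch to 7 (step 4) and the branch to 17 (steps 6–8) join at steps 5 and 9.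

Least certain steps:

Step 9 (key step, proposed new method). The most likely failure is slow electrocyclic opening of the push–pull cyclobutenone. The donor oxygen on C3 stabilises the ring, so temperatures may be needed at which 17 isomerises by silyl shift to a silylketene, or at which the vinylketene is consumed by acylating the product phenol or by dimerising.
Fallback (known chemistry, from 5, rejoining at 24): ring A is brought in intact by a copper-mediated Chan–Lam–Evans ether coupling. Commercial 5-bromobenzene-1,3-diol is mono-benzylated with 23 (K2CO3, acetone; statistical, diol recycled) to 3-(benzyloxy)-5-bromophenol F1. This is silylated with 4 and imidazole to [3-(benzyloxy)-5-bromophenoxy]triisopropylsilane F2. Bromine–lithium exchange (n-BuLi, THF, −78 °C) gives [3-(benzyloxy)-5-(triisopropylsilyloxy)phenyl]lithium F3, which is trapped with B(O-i-Pr)3 and worked up with aqueous NH4Cl to [3-(benzyloxy)-5-(triisopropylsilyloxy)phenyl]boronic acid F4. Coupling of F4 with 5 (Cu(OAc)2, pyridine, 4 Å molecular sieves, CH2Cl2, air, rt), a reaction known to accept doubly ortho-substituted phenols, should give 24. Steps 11–13 follow unchanged and steps 4–10 fall away.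

Step 5. The most likely failure is decomposition or oligomerisation of the strained vinylogous acid chloride 8 before the hindered phenoxide adds; acylation of 5 by residual oxalyl chloride is a second risk.
Fallback (from 5, rejoining at 9): the four-membered ring is built on the aryl oxygen by a ketene–ynol ether [2+2] cycloaddition. Compound 5 is treated with KH and trichloroethylene (THF) to give the (E)-1,2-dichlorovinyl ether F5. n-BuLi (2.2 equiv, −78 °C) converts it through elimination and chlorine–lithium exchange into lithium {[2,6-bis(benzyloxy)-4-(triisopropylsilyloxy)phenoxy]ethynyl}ide F6, and methanol quench gives [3,5-bis(benzyloxy)-4-(ethynyloxy)phenoxy]triisopropylsilane F7. Ketene gas (CH2=C=O, from a ketene generator) in CH2Cl2 at 0 °C should add across the ynol ether with the same polarity control to give 9.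

Step 8. The most likely failure is incomplete elimination from any trans isomer carried over from step 7, and loss of the sensitive ynol ether by hydration or silyl migration during isolation.
Fallback (from 15, rejoining at 17): the alkyne is formed by carbenoid rearrangement, which does not depend on alkene geometry. Bromination of 15 (Br2, CH2Cl2, −78 °C) gives (1,2,2-tribromoethoxy)triisopropylsilane F8, and Et3N in the same flask gives (2,2-dibromoethenyloxy)triisopropylsilane F9. n-BuLi (2.1 equiv, THF, −78 °C) effects bromine–lithium exchange and a Fritsch–Buttenberg–Wiechell 1,2-shift (the second half of a Corey–Fuchs sequence) to give 16, which is protonated to 17 as in step 8.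

Step 1. The most likely failure is over-oxidation or attack at an ortho carbon, because the para carbon is flanked by two benzyloxy groups; poor contact between the lipophilic phenol and the aqueous radical salt is a further risk.
Fallback (from 1, rejoining at 3): the Elbs persulfate oxidation hydroxylates para to the phenoxide without passing through the quinone. K2S2O8 in aqueous NaOH–pyridine gives potassium 2,6-bis(benzyloxy)-4-hydroxyphenyl sulfate F10, and brief warming with dilute HCl hydrolyses the sulfate to 3; step 2 is then not needed.

Step 12. The most likely failure is incomplete sulfation of the second phenol together with C-sulfonation of the electron-rich ring A, and loss of material when the amphiphilic disodium salt is isolated.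
Fallback (from 25, rejoining at 28): the sulfates are introduced in protected, neutral form. Compound 25 with 2,2,2-trichloroethyl chlorosulfate, Et3N and 4-(dimethylamino)pyridine in THF gives the bis(2,2,2-trichloroethyl sulfate) diester F11, which can be chromatographed. Pd/C with HCO2NH4 in MeOH then removes the trichloroethyl groups and the three benzyl ethers together, giving diammonium 3-[2,6-dihydroxy-4-(sulfonatooxy)phenoxy]-5-hydroxyphenyl sulfate F12. The cold acidic resin of step 13 releases 28.

## Further compounds

F1 | step 9 | 3-(benzyloxy)-5-bromophenol | Oc1cc(Br)cc(OCc2ccccc2)c1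
F2 | step 9 | [3-(benzyloxy)-5-bromophenoxy]triisopropylsilane | Brc1cc(OCc2ccccc2)cc(O[Si](C(C)C)(C(C)C)C(C)C)c1
F3 | step 9 | [3-(benzyloxy)-5-(triisopropylsilyloxy)phenyl]lithium | [Li]c1cc(OCc2ccccc2)cc(O[Si](C(C)C)(C(C)C)C(C)C)c1
F4 | step 9 | [3-(benzyloxy)-5-(triisopropylsilyloxy)phenyl]boronic acid | OB(O)c1cc(OCc2ccccc2)cc(O[Si](C(C)C)(C(C)C)C(C)C)c1
F5 | step 5 | {3,5-bis(benzyloxy)-4-[(E)-1,2-dichloroethenyloxy]phenoxy}triisopropylsilane | Cl/C=C(/Cl)Oc1c(OCc2ccccc2)cc(O[Si](C(C)C)(C(C)C)C(C)C)cc1OCc1ccccc1
F6 | step 5 | lithium {[2,6-bis(benzyloxy)-4-(triisopropylsilyloxy)phenoxy]ethynyl}ide | [Li]C#COc1c(OCc2ccccc2)cc(O[Si](C(C)C)(C(C)C)C(C)C)cc1OCc1ccccc1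
F7 | step 5 | [3,5-bis(benzyloxy)-4-(ethynyloxy)phenoxy]triisopropylsilane | C#COc1c(OCc2ccccc2)cc(O[Si](C(C)C)(C(C)C)C(C)C)cc1OCc1ccccc1
F8 | step 8 | (1,2,2-tribromoethoxy)triisopropylsilane (racemic) | BrC(Br)C(Br)O[Si](C(C)C)(C(C)C)C(C)C
F9 | step 8 | (2,2-dibromoethenyloxy)triisopropylsilane | BrC(Br)=CO[Si](C(C)C)(C(C)C)C(C)C
F10 | step 1 | potassium 2,6-bis(benzyloxy)-4-hydroxyphenyl sulfate | [K+].[O-]S(=O)(=O)Oc1c(OCc2ccccc2)cc(O)cc1OCc1ccccc1
F11 | step 12 | 3-(benzyloxy)-5-{2,6-bis(benzyloxy)-4-[(2,2,2-trichloroethoxy)sulfonyloxy]phenoxy}phenyl 2,2,2-trichloroethyl sulfate | ClC(Cl)(Cl)COS(=O)(=O)Oc1cc(OCc2ccccc2)cc(Oc2c(OCc3ccccc3)cc(OS(=O)(=O)OCC(Cl)(Cl)Cl)cc2OCc2ccccc2)c1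
F12 | step 12 | diammonium 3-[2,6-dihydroxy-4-(sulfonatooxy)phenoxy]-5-hydroxyphenyl sulfate | [NH4+].[NH4+].[O-]S(=O)(=O)Oc1cc(O)cc(Oc2c(O)cc(OS(=O)(=O)[O-])cc2O)c1
A1 | alternative 1 | {2-[3-(tert-butyldimethylsilyloxy)phenoxy]-1,3-phenylene}bis(oxy)bis(tert-butyldimethylsilane) | CC(C)(C)[Si](C)(C)Oc1cccc(Oc2c(O[Si](C)(C)C(C)(C)C)cccc2O[Si](C)(C)C(C)(C)C)c1
A2 | alternative 1 | bis(pinacolboronate) of A1 at C5 and C4' | CC(C)(C)[Si](C)(C)Oc1cc(B2OC(C)(C)C(C)(C)O2)cc(Oc2c(O[Si](C)(C)C(C)(C)C)cc(B3OC(C)(C)C(C)(C)O3)cc2O[Si](C)(C)C(C)(C)C)c1
A3 | alternative 1 | 3-[2,6-bis(tert-butyldimethylsilyloxy)-4-hydroxyphenoxy]-5-(tert-butyldimethylsilyloxy)phenol | CC(C)(C)[Si](C)(C)Oc1cc(O)cc(Oc2c(O[Si](C)(C)C(C)(C)C)cc(O)cc2O[Si](C)(C)C(C)(C)C)c1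
A4 | alternative 2 | 3-(benzyloxy)-5-(triisopropylsilyloxy)phenol | Oc1cc(OCc2ccccc2)cc(O[Si](C(C)C)(C(C)C)C(C)C)c1
A5 | alternative 2 | dibenzyl 2-[3-(benzyloxy)-5-(triisopropylsilyloxy)phenoxy]propanedioate | O=C(OCc1ccccc1)C(Oc1cc(OCc2ccccc2)cc(O[Si](C(C)C)(C(C)C)C(C)C)c1)C(=O)OCc1ccccc1
A6 | alternative 2 | dibenzyl (E)-3-(benzyloxy)pent-2-enedioate | O=C(OCc1ccccc1)/C=C(/OCc1ccccc1)CC(=O)OCc1ccccc1
A7 | alternative 2 | dibenzyl 2-(benzyloxy)-5-[3-(benzyloxy)-5-(triisopropylsilyloxy)phenoxy]-4,6-dihydroxybenzene-1,3-dicarboxylate | O=C(OCc1ccccc1)c1c(O)c(Oc2cc(OCc3ccccc3)cc(O[Si](C(C)C)(C(C)C)C(C)C)c2)c(O)c(C(=O)OCc2ccccc2)c1OCc1ccccc1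
A8 | alternative 3 | methyl (E)-3-(benzyloxy)-6-[3-(benzyloxy)-5-(triisopropylsilyloxy)phenoxy]-5-oxohex-3-enoate | COC(=O)C/C(OCc1ccccc1)=C\C(=O)COc1cc(OCc2ccccc2)cc(O[Si](C(C)C)(C(C)C)C(C)C)c1
A9 | alternative 3 | 5-(benzyloxy)-2-[3-(benzyloxy)-5-(triisopropylsilyloxy)phenoxy]benzene-1,3-diol | Oc1cc(OCc2ccccc2)cc(O)c1Oc1cc(OCc2ccccc2)cc(O[Si](C(C)C)(C(C)C)C(C)C)c1
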